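**Two readings.** 49.1% of the starting material left in oak and 60.1% left in birch at 20.0 min are the two readings I reckon this flask from. In each run, enzyme turns starting material into target, while second substrate goes in by portions.

| setting | oak | birch | flask |
|---|---|---|---|
| starting material | 0.070 M | 0.11 M | 0.050 M |
| second substrate | 0.025 M (in portions, 3) | 0.025 M (in portions, 3) | 0.0250 M (in portions, 3) |
| enzyme | 46 µM | 46 µM | 46 µM |
| remark | run made earlier; portions every 2.0 min | run made earlier; portions every 2.0 min | the portions of second substrate follow each other after 2.0 min, the first at the start |
| time |  |  | 20 min |

- oak (time / min: target / %, starting material / %): 2.00: 6.4, 94.4; 5.00: 14.2, 85.7; 10.0: 26.8, 72.3; 15.0: 40.5, 59.4; 20.0: 52.0, 49.1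
- birch (time / min: target / %, starting material / %): 1.50: 2.5, 97.0; 3.00: 6.3, 93.7; 6.00: 12.0, 88.2; 10.0: 19.5, 79.5; 20.0: 39.5, 60.1

(each reading ± 0.5 percentage points)

- amount of target in the flask at 20 min, in percent of the starting material charged
- amount of starting material in the flask at 20 min, in percent of the starting material charged

- the analysis behind the earlier runs scatters by 0.5 percentage points, standard deviation

**The reach.** Let c be the charge of starting material, a what is left of it, t the time, and K the Michaelis constant. If the rate is V a/(K + a), integration gives V t = (c − a) + K ln(c/a). Oak and birch share enzyme, portions and time, so I set this sum equal for both. Read from these scattered readings, that gives K = 0.0409 M and W = V t = 0.0647 M. I call W the reach: on this rule, the sum that this enzyme charge pays in this time, with the portions held as they are.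

**The curve.** The flask has the same enzyme, portions and time, with c = 0.050 M. By my reckoning, it starts by losing 0.0356 /min of its charge. On the same rule, target crosses starting material at 16.5 min. For 20 min, rewrite the rule as a = c exp((c − a − W)/K) and guess 0.0250 M, which is half of the charge. This returns 0.0189 M. The mean of guess and answer, put back, returns 0.0204 M, and the next mean returns 0.0208 M. So I commit to 41.6% left and 58.4% target, on a curve heading for 100% target.

**The forecast.** It gives 59% target (54% to 64%) and 41% starting material (36% to 46%), which are its figures and not mine, and adds: “Km is loosely determined, so the spread is a few points”.

**The result.** The flask gives 60.4% target and 39.5% starting material at 20.0 min, and it is still moving: at 200 min it holds 100% target.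

    starting material + enzyme ⇌ complex A (K = 50.1 /M, k = 203 /M/s)
    complex A → enzyme + target (k = 1.11 /s)
    second substrate + enzyme ⇌ complex B (K = 61.8 /M, k = 5940 /M/s)
    complex B → enzyme + second product (k = 0.337 /s)
    2 second substrate → self-condensation product (k = 0.532 /M/s)
    complex B → spent catalyst (k = 0.00100 /s)

**Same reach.** One more flask, charged with 0.12 M of starting material, keeps 62.3% of it at 20.0 min. Put into the reach sum, that reads 0.0646 M, against 0.0647 M from oak and birch.

The numbers in the tables are simulated on assumed constants, and the scatter is random.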